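**Plan**

- Retrosynthesis: remove the three O-protecting groups; cut the S2–C3 bond of the thiolactone, which goes back to the O2–C3 bond of an isobenzofuran-1(3H)-thione with the same carbon skeleton; return C1=S to C1=O; cut C3–C3a together with the lactone C1–O2 bond (aryllithium plus α-silyloxy aldehyde); cut the aryl–prenyl and aryl–carbonyl bonds.
- Forward: hydroquinone receives the carboxamide (anionic ortho-Fries), bromine and then the prenyl group. Ortho-lithiation and aldehyde addition join the side chain and close the furanone ring. Oxygen-to-sulfur exchange at C1 and ring transposition then give the thiophenone ring, and deprotection finishes the route.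
- Enabling feature: the ring S2–C1(=O)–C7a–C3a–C3 of the benzo[c]thiophen-1(3H)-one is the thiol-ester isomer of the ring O2–C1(=S)–C7a–C3a–C3 of a thionophthalide. Because C=O/C–S is stronger than C=S/C–O, the oxygen heterocycle, which is easy to make stereodefined, can be isomerised downhill into the sulfur heterocycle.
- Stereochemistry: C1′ (R) comes from (R)-1,2-epoxyheptane. C3 (S) is set by Felkin–Anh addition of the aryllithium to the (R)-α-silyloxy aldehyde and is carried through the transposition by two consecutive inversions.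

Key step: step 12

Remark: the (3S,1′R) configuration is the anti arrangement of the C3 heteroatom and the C1′ oxygen, which is the Felkin adduct of an aryl nucleophile and an (R)-α-silyloxy aldehyde; (R)-1,2-epoxyheptane is taken as a purchasable enantiopure epoxide.

**Route**

Step 1
Reactants: 1 hydroquinone; 2 diethylcarbamoyl chloride
Product: 3 4-hydroxyphenyl N,N-diethylcarbamate
Conditions: 1 (3 equiv), K2CO3, MeCN, 60 °C, N2; aqueous wash removes surplus 1
Reagents that add atoms: none
Why: O-carbamoylation of a phenoxide (acyl substitution at the carbamoyl chloride), kept at the mono stage by the threefold excess of the symmetrical, water-soluble diol.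

Step 2
Reactants: 3 4-hydroxyphenyl N,N-diethylcarbamate
Product: 4 4-(methoxymethoxy)phenyl N,N-diethylcarbamate
Conditions: MOMCl, i-Pr2NEt, CH2Cl2, 0 °C → rt
Reagents that add atoms: chloromethyl methyl ether, COCCl
Why: Williamson-type O-alkylation (MOM protection) of the remaining phenol gives an acetal that tolerates organolithium bases, ranks below the carbamate as an ortho director and is removed by acid at the end.

Step 3
Reactants: 4 4-(methoxymethoxy)phenyl N,N-diethylcarbamate
Product: 6 N,N-diethyl-2-hydroxy-5-(methoxymethoxy)benzamide, via ortho-lithiated carbamate 5 (not isolated)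
Conditions: s-BuLi, TMEDA, THF, −78 °C; then rt; AcOH
Reagents that add atoms: none
Why: Directed ortho-metalation beside the O-carbamate (the strongest director present, with two equivalent ortho positions) is followed on warming by the anionic ortho-Fries rearrangement (1,3 O→C carbamoyl shift), which places the carboxamide next to a liberated phenol.

Step 4
Reactants: 6 N,N-diethyl-2-hydroxy-5-(methoxymethoxy)benzamide
Product: 7 3-bromo-N,N-diethyl-2-hydroxy-5-(methoxymethoxy)benzamide
Conditions: NBS (1.0 equiv), MeCN, 0 °C, dark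
Reagents that add atoms: N-bromosuccinimide, O=C1CCC(=O)N1Br
Why: Electrophilic aromatic bromination is directed by the free phenol to its only open ortho position (its para position carries the acetal oxygen, and C4 and C6 are deactivated by the para or ortho carboxamide), as in the ortho-bromination of 4-alkoxyphenols.

Step 5
Reactants: 7 3-bromo-N,N-diethyl-2-hydroxy-5-(methoxymethoxy)benzamide
Product: 8 3-bromo-N,N-diethyl-2,5-bis(methoxymethoxy)benzamide
Conditions: NaH, MOMCl, DMF, 0 °C → rt
Reagents that add atoms: chloromethyl methyl ether, COCCl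
Why: Williamson etherification through the sodium phenoxide, chosen because the phenol is flanked on both sides and hydrogen-bonded to the amide.

Step 6
Reactants: 8 3-bromo-N,N-diethyl-2,5-bis(methoxymethoxy)benzamide; 9 prenyl bromide (1-bromo-3-methylbut-2-ene)
Product: 11 N,N-diethyl-2,5-bis(methoxymethoxy)-3-(3-methylbut-2-en-1-yl)benzamide, via aryllithium 10 (not isolated)
Conditions: n-BuLi, THF, −78 °C; CuBr·SMe2 (10 mol %), 9, −78 → 0 °C
Reagents that add atoms: none
Why: Bromine–lithium exchange, faster at −78 °C than addition to the diethylamide or ring deprotonation, gives an OMOM-chelated aryllithium whose copper-catalysed SN2 alkylation with the primary allylic bromide should deliver the linear prenyl arene.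

Step 7
Reactants: 12 (R)-1,2-epoxyheptane
Product: 13 (3R)-oct-1-en-3-ol
Conditions: Me3S+ I− (3 equiv), n-BuLi, THF, −10 °C → rt; H2O
Reagents that add atoms: trimethylsulfonium iodide, C[S+](C)C.[I-]
Why: One-carbon homologation of a terminal epoxide to an allylic alcohol with excess dimethylsulfonium methylide (ring opening at the CH2 terminus, then ylide-mediated β-elimination of dimethyl sulfide), which does not touch the carbinol stereocentre.

Step 8
Reactants: 13 (3R)-oct-1-en-3-ol
Product: 14 (3R)-3-(triisopropylsilyloxy)oct-1-ene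
Conditions: TIPSOTf, 2,6-lutidine, CH2Cl2, 0 °C → rt
Reagents that add atoms: triisopropylsilyl trifluoromethanesulfonate, CC(C)[Si](OS(=O)(=O)C(F)(F)F)(C(C)C)C(C)C
Why: Silylation of the secondary alcohol with the silyl triflate; the bulky, non-chelating triisopropylsilyl ether is chosen to enforce Felkin–Anh control in the coupling and to resist 1,2 O→O silyl migration in the alkoxide formed there.

Step 9
Reactants: 14 (3R)-3-(triisopropylsilyloxy)oct-1-ene
Product: 16 (2R)-2-(triisopropylsilyloxy)heptanal, via ozonide 15 (not isolated)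
Conditions: O3, CH2Cl2, −78 °C; PPh3, −78 °C → rt; used at once
Reagents that add atoms: ozone, [O-][O+]=O
Why: Ozonolysis with reductive work-up cuts the terminal alkene to the α-silyloxy aldehyde under cold, neutral conditions that should not epimerise the α-carbon.

Step 10
Reactants: 11 N,N-diethyl-2,5-bis(methoxymethoxy)-3-(3-methylbut-2-en-1-yl)benzamide; 16 (2R)-2-(triisopropylsilyloxy)heptanal
Product: 19 (3S)-4,7-bis(methoxymethoxy)-6-(3-methylbut-2-en-1-yl)-3-[(1R)-1-(triisopropylsilyloxy)hexyl]isobenzofuran-1(3H)-one, via aryllithium 17 (not isolated), via hydroxy amide 18 (not isolated)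
Conditions: s-BuLi, TMEDA, THF, −78 °C; 16, −78 °C; AcOH, −78 °C; crude 18 in PhMe, AcOH (cat.), 90 °C; chromatography
Reagents that add atoms: none
Why: Directed ortho-metalation at the one ring position flanked by the tertiary amide and an OMOM group gives an aryllithium whose 1,2-addition to the α-silyloxy aldehyde should follow the polar Felkin–Anh model (silyloxy group anti to the incoming aryl), setting the benzylic carbinol as S, anti to the silyloxy carbon; heating the crude hydroxy amide lactonises it by acyl substitution with loss of diethylamine, which leaves both stereocentres untouched.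

Step 11
Reactants: 19 (3S)-4,7-bis(methoxymethoxy)-6-(3-methylbut-2-en-1-yl)-3-[(1R)-1-(triisopropylsilyloxy)hexyl]isobenzofuran-1(3H)-one
Product: 20 (3S)-4,7-bis(methoxymethoxy)-6-(3-methylbut-2-en-1-yl)-3-[(1R)-1-(triisopropylsilyloxy)hexyl]isobenzofuran-1(3H)-thione
Conditions: Lawesson's reagent (0.7 equiv), PhMe, 110 °C
Reagents that add atoms: Lawesson's reagent, COc1ccc(cc1)P1(=S)SP(=S)(S1)c1ccc(OC)cc1
Why: Thionation of the lactone carbonyl with Lawesson's reagent (oxygen–sulfur exchange through a four-membered P–S–C–O intermediate), a reaction known for phthalides that involves no bond to C3.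

Step 12
Reactants: 20 (3S)-4,7-bis(methoxymethoxy)-6-(3-methylbut-2-en-1-yl)-3-[(1R)-1-(triisopropylsilyloxy)hexyl]isobenzofuran-1(3H)-thione
Product: 22 (3S)-4,7-bis(methoxymethoxy)-6-(3-methylbut-2-en-1-yl)-3-[(1R)-1-(triisopropylsilyloxy)hexyl]benzo[c]thiophen-1(3H)-one, via bromo thiocarboxylate 21 (not isolated)
Conditions: Bu4NBr (20 mol %), MeCN, 80 °C, sealed tube, Ar
Reagents that add atoms: none
Why: Proposed new method: bromide attacks C3 of 20 anti to the ring oxygen (SN2, inversion) and releases the ortho-thiocarboxylate 21, whose sulfur then displaces bromide from the same carbon (second SN2, inversion), so that the O2–C3 bond is traded for S2–C3 with net retention and the halide is returned. The closest known reactions are the halide-catalysed thione-to-thiol isomerisations of thionolactones, O-alkyl thionoesters and cyclic thionocarbonates; transfer of configuration at a secondary benzylic C3 of an isobenzofuranthione has not been demonstrated, hence the label. The thiophenone ring closes in the 5-exo-tet mode, and the closure is irreversible because C=O/C–S is stronger than C=S/C–O. No stereocentre is created; the C3 configuration is governed by the two consecutive inversions and C1′ is a spectator. The step needs substitution rather than ionisation at C3 and S- rather than O-alkylation of the ambident anion: the ortho thioacyl group and the β-silyloxy substituent both disfavour a benzylic cation, the silyl ether cannot participate, and O-closure only regenerates 20 whereas S-closure is the soft–soft and thermodynamically favoured path. A low bromide loading should keep the intramolecular closure of 21 faster than bromide-for-bromide exchange, the one event that would epimerise C3.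

Step 13
Reactants: 22 (3S)-4,7-bis(methoxymethoxy)-6-(3-methylbut-2-en-1-yl)-3-[(1R)-1-(triisopropylsilyloxy)hexyl]benzo[c]thiophen-1(3H)-one
Product: 23 (3S)-3-[(1R)-1-hydroxyhexyl]-4,7-bis(methoxymethoxy)-6-(3-methylbut-2-en-1-yl)benzo[c]thiophen-1(3H)-one
Conditions: HF·pyridine, pyridine, THF, 0 °C → rt
Reagents that add atoms: none
Why: Fluoride-driven Si–O cleavage in an acidic, buffered medium frees the side-chain alcohol without forming an alkoxide that could attack the thiolactone carbonyl.

Step 14
Reactants: 23 (3S)-3-[(1R)-1-hydroxyhexyl]-4,7-bis(methoxymethoxy)-6-(3-methylbut-2-en-1-yl)benzo[c]thiophen-1(3H)-one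
Product: 24 asperglaucin A, (3S)-4,7-dihydroxy-3-[(1R)-1-hydroxyhexyl]-6-(3-methylbut-2-en-1-yl)benzo[c]thiophen-1(3H)-one
Conditions: 3 M aq. HCl, MeOH, THF, rt, Ar (degassed)
Reagents that add atoms: none
Why: Acid-catalysed acetal exchange (methanolysis of both aryl MOM ethers to dimethoxymethane) at room temperature, conditions that ortho-prenyl phenols and five-membered thiolactones should survive.

**Compound list**

1 | hydroquinone | Oc1ccc(O)cc1 | starting material
2 | diethylcarbamoyl chloride | CCN(CC)C(Cl)=O | starting material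
3 | 4-hydroxyphenyl N,N-diethylcarbamate | CCN(CC)C(=O)Oc1ccc(O)cc1 | intermediate
4 | 4-(methoxymethoxy)phenyl N,N-diethylcarbamate | CCN(CC)C(=O)Oc1ccc(OCOC)cc1 | intermediate
5 | 2-lithio-4-(methoxymethoxy)phenyl N,N-diethylcarbamate | CCN(CC)C(=O)Oc1ccc(OCOC)cc1[Li] | intermediate
6 | N,N-diethyl-2-hydroxy-5-(methoxymethoxy)benzamide | CCN(CC)C(=O)c1cc(OCOC)ccc1O | intermediate
7 | 3-bromo-N,N-diethyl-2-hydroxy-5-(methoxymethoxy)benzamide | CCN(CC)C(=O)c1cc(OCOC)cc(Br)c1O | intermediate
8 | 3-bromo-N,N-diethyl-2,5-bis(methoxymethoxy)benzamide | CCN(CC)C(=O)c1cc(OCOC)cc(Br)c1OCOC | intermediate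
9 | prenyl bromide (1-bromo-3-methylbut-2-ene) | CC(C)=CCBr | starting material
10 | N,N-diethyl-3-lithio-2,5-bis(methoxymethoxy)benzamide | CCN(CC)C(=O)c1cc(OCOC)cc([Li])c1OCOC | intermediate
11 | N,N-diethyl-2,5-bis(methoxymethoxy)-3-(3-methylbut-2-en-1-yl)benzamide | CCN(CC)C(=O)c1cc(OCOC)cc(CC=C(C)C)c1OCOC | intermediate
12 | (R)-1,2-epoxyheptane | CCCCC[C@@H]1CO1 | starting material
13 | (3R)-oct-1-en-3-ol | CCCCC[C@@H](O)C=C | intermediate
14 | (3R)-3-(triisopropylsilyloxy)oct-1-ene | CCCCC[C@@H](O[Si](C(C)C)(C(C)C)C(C)C)C=C | intermediate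
15 | 3-[(1R)-1-(triisopropylsilyloxy)hexyl]-1,2,4-trioxolane (ozonide, both ring epimers) | CCCCC[C@@H](O[Si](C(C)C)(C(C)C)C(C)C)C1OCOO1 | intermediate
16 | (2R)-2-(triisopropylsilyloxy)heptanal | CCCCC[C@@H](O[Si](C(C)C)(C(C)C)C(C)C)C=O | intermediate
17 | N,N-diethyl-2-lithio-3,6-bis(methoxymethoxy)-5-(3-methylbut-2-en-1-yl)benzamide | CCN(CC)C(=O)c1c([Li])c(OCOC)cc(CC=C(C)C)c1OCOC | intermediate
18 | N,N-diethyl-2-[(1S,2R)-1-hydroxy-2-(triisopropylsilyloxy)heptyl]-3,6-bis(methoxymethoxy)-5-(3-methylbut-2-en-1-yl)benzamide | CCCCC[C@@H](O[Si](C(C)C)(C(C)C)C(C)C)[C@@H](O)c1c(OCOC)cc(CC=C(C)C)c(OCOC)c1C(=O)N(CC)CC | intermediate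
19 | (3S)-4,7-bis(methoxymethoxy)-6-(3-methylbut-2-en-1-yl)-3-[(1R)-1-(triisopropylsilyloxy)hexyl]isobenzofuran-1(3H)-one | CCCCC[C@@H](O[Si](C(C)C)(C(C)C)C(C)C)[C@H]1OC(=O)c2c(OCOC)c(CC=C(C)C)cc(OCOC)c21 | intermediate
20 | (3S)-4,7-bis(methoxymethoxy)-6-(3-methylbut-2-en-1-yl)-3-[(1R)-1-(triisopropylsilyloxy)hexyl]isobenzofuran-1(3H)-thione | CCCCC[C@@H](O[Si](C(C)C)(C(C)C)C(C)C)[C@H]1OC(=S)c2c(OCOC)c(CC=C(C)C)cc(OCOC)c21 | intermediate
21 | tetrabutylammonium 2-[(1R,2R)-1-bromo-2-(triisopropylsilyloxy)heptyl]-3,6-bis(methoxymethoxy)-5-(3-methylbut-2-en-1-yl)benzenecarbothioate | CCCCC[C@@H](O[Si](C(C)C)(C(C)C)C(C)C)[C@H](Br)c1c(OCOC)cc(CC=C(C)C)c(OCOC)c1C(=O)[S-].CCCC[N+](CCCC)(CCCC)CCCC | intermediate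
22 | (3S)-4,7-bis(methoxymethoxy)-6-(3-methylbut-2-en-1-yl)-3-[(1R)-1-(triisopropylsilyloxy)hexyl]benzo[c]thiophen-1(3H)-one | CCCCC[C@@H](O[Si](C(C)C)(C(C)C)C(C)C)[C@H]1SC(=O)c2c(OCOC)c(CC=C(C)C)cc(OCOC)c21 | intermediate
23 | (3S)-3-[(1R)-1-hydroxyhexyl]-4,7-bis(methoxymethoxy)-6-(3-methylbut-2-en-1-yl)benzo[c]thiophen-1(3H)-one | CCCCC[C@@H](O)[C@H]1SC(=O)c2c(OCOC)c(CC=C(C)C)cc(OCOC)c21 | intermediate
24 | asperglaucin A, (3S)-4,7-dihydroxy-3-[(1R)-1-hydroxyhexyl]-6-(3-methylbut-2-en-1-yl)benzo[c]thiophen-1(3H)-one | CCCCC[C@@H](O)[C@H]1SC(=O)c2c(O)c(CC=C(C)C)cc(O)c21 | target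

**Step count and risks**

Total step count: 14. Longest linear sequence: 11 steps (steps 1–6 and 10–14, from hydroquinone); the aldehyde branch is steps 7–9.

Steps most likely to fail:

1. Step 12. The C3 configuration may erode, either by heterolysis of the benzylic C3–O bond ahead of bromide attack (the C4 oxygen substituent can stabilise a cation) or by bromide-for-bromide exchange on the open intermediate before it closes. The reaction may also stall because backside attack at the crowded C3 is slow. The fallback uses known chemistry, sets out from hydroxy amide 18 (isolated after the cold quench of step 10 instead of being heated) and comes back at thiolactone 22. It carries out the two inversions one at a time with internal nucleophiles. MsCl/Et3N (CH2Cl2, 0 °C) sulfonylates the benzylic hydroxyl, and the neighbouring carboxamide oxygen displaces the sulfonate with inversion to give the (3R)-configured cyclic iminium ether mesylate F1. Anhydrous NaSH (MeCN, 0 °C) adds to the iminium carbon and expels the ring alkoxide, as in the imidate-salt route to thioamides, to give the syn-hydroxy thioamide F2. A second treatment with MsCl/Et3N lets the thioamide sulfur displace the sulfonate with inversion, the cyclodehydration that converts hydroxy thioamides into thiazolines, to give the (3S)-configured cyclic thioiminium mesylate F3. Aqueous NaH2PO4 then hydrolyses the C=N+ bond to 22.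

2. Step 10. Facial selectivity in the carbonyl addition may be poor, since a bulky amide-chelated aryllithium may follow the Felkin–Anh preference only weakly, so that much syn adduct forms. The fallback sets out from 11 and 16 and comes back at lactone 19. The addition is run as before, but the crude hydroxy amides are separated on silica after the cold quench. The anti adduct 18 is lactonised by heating, with retention. Its carbinol epimer, the syn-hydroxy amide F4, is treated with MsCl/Et3N so that the carboxamide oxygen closes the ring with inversion to the (3S)-configured cyclic iminium ether mesylate F5, which aqueous NaH2PO4 hydrolyses to the same lactone 19. Both adducts converge, so the selectivity of the addition no longer limits the route.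

3. Step 11. Oxygen–sulfur exchange may be slow at a carbonyl shielded by the C7 OMOM group, so that the temperature and time required bring acetal cleavage by acidic phosphorus by-products and premature, uncatalysed isomerisation with loss of control at C3. The fallback sets out from lactone 19 and comes back at thionolactone 20. The carbonyl oxygen is alkylated with Et3O+ BF4− (CH2Cl2, 2,6-di-tert-butylpyridine, rt) to give the O-ethyl lactonium tetrafluoroborate F6. Anhydrous NaSH (MeCN, 0 °C) then adds to the dioxycarbenium carbon and expels ethanol to give 20 at or below room temperature, without a phosphorus–sulfur reagent.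

**Further compounds**

F1 | step 12 | N-[(3R)-4,7-bis(methoxymethoxy)-6-(3-methylbut-2-en-1-yl)-3-[(1R)-1-(triisopropylsilyloxy)hexyl]isobenzofuran-1(3H)-ylidene]-N-ethylethanaminium methanesulfonate | CCCCC[C@@H](O[Si](C(C)C)(C(C)C)C(C)C)[C@@H]1OC(=[N+](CC)CC)c2c(OCOC)c(CC=C(C)C)cc(OCOC)c21.CS(=O)(=O)[O-]
F2 | step 12 | N,N-diethyl-2-[(1R,2R)-1-hydroxy-2-(triisopropylsilyloxy)heptyl]-3,6-bis(methoxymethoxy)-5-(3-methylbut-2-en-1-yl)benzenecarbothioamide | CCCCC[C@@H](O[Si](C(C)C)(C(C)C)C(C)C)[C@H](O)c1c(OCOC)cc(CC=C(C)C)c(OCOC)c1C(=S)N(CC)CC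
F3 | step 12 | N-[(3S)-4,7-bis(methoxymethoxy)-6-(3-methylbut-2-en-1-yl)-3-[(1R)-1-(triisopropylsilyloxy)hexyl]benzo[c]thiophen-1(3H)-ylidene]-N-ethylethanaminium methanesulfonate | CCCCC[C@@H](O[Si](C(C)C)(C(C)C)C(C)C)[C@H]1SC(=[N+](CC)CC)c2c(OCOC)c(CC=C(C)C)cc(OCOC)c21.CS(=O)(=O)[O-]
F4 | step 10 | N,N-diethyl-2-[(1R,2R)-1-hydroxy-2-(triisopropylsilyloxy)heptyl]-3,6-bis(methoxymethoxy)-5-(3-methylbut-2-en-1-yl)benzamide | CCCCC[C@@H](O[Si](C(C)C)(C(C)C)C(C)C)[C@H](O)c1c(OCOC)cc(CC=C(C)C)c(OCOC)c1C(=O)N(CC)CC
F5 | step 10 | N-[(3S)-4,7-bis(methoxymethoxy)-6-(3-methylbut-2-en-1-yl)-3-[(1R)-1-(triisopropylsilyloxy)hexyl]isobenzofuran-1(3H)-ylidene]-N-ethylethanaminium methanesulfonate | CCCCC[C@@H](O[Si](C(C)C)(C(C)C)C(C)C)[C@H]1OC(=[N+](CC)CC)c2c(OCOC)c(CC=C(C)C)cc(OCOC)c21.CS(=O)(=O)[O-]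
F6 | step 11 | (3S)-1-ethoxy-4,7-bis(methoxymethoxy)-6-(3-methylbut-2-en-1-yl)-3-[(1R)-1-(triisopropylsilyloxy)hexyl]-3H-isobenzofuran-2-ium tetrafluoroborate | CCCCC[C@@H](O[Si](C(C)C)(C(C)C)C(C)C)[C@H]1[O+]=C(OCC)c2c(OCOC)c(CC=C(C)C)cc(OCOC)c21.F[B-](F)(F)F
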